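**Retrosynthetic overview**

- Target 21 comes from 19 by removal of the 3-O-MOM group and Pd(0) cleavage of three allyl ethers; 19 comes from the 5,7-difluoroflavone 17 by exchange of both ring-A fluorides for allyloxide.
- 17 is disconnected at O1–C8a (intramolecular SNAr) to the 2-alkoxy-1,3-diketone 15; this closes the pyranone (ring C), the only ring formed, while rings A and B are bought.
- 15 is disconnected at C2–C3 (enolate aroylation) to ketone 11 and 4-(allyloxy)benzoyl chloride 13; 11 at C4–C4a (aryllithium plus MOM-glycolic Weinreb amide 9); the prenyl groups come from two lithiation/alkylations of 1,3,5-trifluorobenzene.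
- The strategy rests on ring A: its carbons alternate oxygen-bearing (C5, C7, C8a) and carbon-bearing (C4a, C6, C8). This maps onto 1,3,5-trifluorobenzene, whose three C–H sites (each between two fluorines) take the two prenyls and the acyl group. The C4 carbonyl then activates C8a–F for ring closure and C5–F/C7–F for alkoxide exchange.
- O4' is carried as an allyl ether (robust acid chloride, leaves with the ring-A allyl groups); O3 is carried as MOM.

Key step: step 8

Remark: diketone 15 is a keto–enol tautomer mixture and is written as its chelated enol; 4-(allyloxy)benzoic acid (12) and methyl glycolate (7) are taken as purchased materials.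

**Route**

Step 1
Reactants: 1 1,3,5-trifluorobenzene; 2 prenyl bromide (1-bromo-3-methylbut-2-ene)
Product: 4 1,3,5-trifluoro-2-(3-methylbut-2-en-1-yl)benzene, via (2,4,6-trifluorophenyl)lithium 3 (not isolated)
Conditions: n-BuLi (1.05 equiv), THF, −78 °C, 1 h; then 2, −78 → −30 °C
Reagents that add atoms: none
Why: Fluorine-directed ortho-lithiation should remove the C–H flanked by two fluorines cleanly at −78 °C, where the aryllithium is stable towards LiF loss, and SN2 attack on the primary allylic bromide then gives the linear prenyl arene.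

Step 2
Reactants: 4 1,3,5-trifluoro-2-(3-methylbut-2-en-1-yl)benzene; 2 prenyl bromide
Product: 6 1,3,5-trifluoro-2,4-bis(3-methylbut-2-en-1-yl)benzene, via [2,4,6-trifluoro-3-(3-methylbut-2-en-1-yl)phenyl]lithium 5 (not isolated)
Conditions: n-BuLi (1.05 equiv), THF, −78 °C, 1 h; then 2, −78 → −30 °C
Reagents that add atoms: none
Why: In this second fluorine-directed ortho-lithiation and SN2 alkylation the two remaining ring hydrogens are equivalent and each lies between two fluorines, so kinetic deprotonation at −78 °C should beat removal of the benzylic–allylic CH2 protons and only one regioisomer can form.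

Step 3
Reactants: 7 methyl glycolate
Product: 8 methyl 2-(methoxymethoxy)acetate
Conditions: MOMCl, i-Pr2NEt, CH2Cl2, 0 °C → rt
Reagents that add atoms: chloromethyl methyl ether (MOMCl), COCCl
Why: Williamson-type MOM etherification of a primary alcohol with an amine base, which leaves the methyl ester untouched.

Step 4
Reactants: 8 methyl 2-(methoxymethoxy)acetate
Product: 9 N-methoxy-2-(methoxymethoxy)-N-methylacetamide
Conditions: MeNHOMe·HCl, i-PrMgCl, THF, −20 → 0 °C
Reagents that add atoms: N,O-dimethylhydroxylamine hydrochloride, CNOC.Cl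
Why: Weinreb amide formation by aminolysis of the ester with the chloromagnesium amide generated in the flask, a standard transformation that the MOM acetal tolerates.

Step 5
Reactants: 6 1,3,5-trifluoro-2,4-bis(3-methylbut-2-en-1-yl)benzene; 9 N-methoxy-2-(methoxymethoxy)-N-methylacetamide
Product: 11 2-(methoxymethoxy)-1-[2,4,6-trifluoro-3,5-bis(3-methylbut-2-en-1-yl)phenyl]ethan-1-one, via [2,4,6-trifluoro-3,5-bis(3-methylbut-2-en-1-yl)phenyl]lithium 10 (not isolated)
Conditions: n-BuLi (1.05 equiv), THF, −78 °C; then 9, −78 → −40 °C; aq. NH4Cl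
Reagents that add atoms: none
Why: A third ortho-lithiation at the only ring C–H left is followed by Weinreb ketone synthesis, in which the chelated tetrahedral adduct survives until the cold aqueous quench and so prevents a second addition.

Step 6
Reactants: 12 4-(allyloxy)benzoic acid
Product: 13 4-(allyloxy)benzoyl chloride
Conditions: (COCl)2, DMF (cat.), CH2Cl2, 0 °C → rt; used crude
Reagents that add atoms: oxalyl chloride, ClC(=O)C(=O)Cl
Why: Acid chloride formation through the Vilsmeier intermediate from oxalyl chloride and catalytic DMF, conditions under which an aryl allyl ether is inert.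

Step 7
Reactants: 11 2-(methoxymethoxy)-1-[2,4,6-trifluoro-3,5-bis(3-methylbut-2-en-1-yl)phenyl]ethan-1-one; 13 4-(allyloxy)benzoyl chloride
Product: 15 1-[4-(allyloxy)phenyl]-2-(methoxymethoxy)-3-[2,4,6-trifluoro-3,5-bis(3-methylbut-2-en-1-yl)phenyl]propane-1,3-dione (chelated enol), via lithium Z-enolate of the ketone 14 (not isolated)
Conditions: LiHMDS (2.1 equiv), THF, −78 °C; then 13, −78 → −20 °C; aq. NH4Cl
Reagents that add atoms: none
Why: Claisen-type C-acylation of the preformed chelated lithium enolate with an aroyl chloride, in which the second equivalent of base converts the more acidic product into its diketonate so that it is not acylated again, at a temperature too low for fluoride displacement.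

Step 8
Reactants: 15 1-[4-(allyloxy)phenyl]-2-(methoxymethoxy)-3-[2,4,6-trifluoro-3,5-bis(3-methylbut-2-en-1-yl)phenyl]propane-1,3-dione
Product: 17 2-[4-(allyloxy)phenyl]-5,7-difluoro-3-(methoxymethoxy)-6,8-bis(3-methylbut-2-en-1-yl)-4H-chromen-4-one, via potassium enolate of the diketone 16 (not isolated)
Conditions: K2CO3 (2 equiv), dry DMF, 60 °C
Reagents that add atoms: none
Why: Carbonate converts the diketone into its U-shaped chelated potassium enolate, whose oxygen on the carbon carrying the 4-(allyloxy)phenyl group adds to an ortho C–F carbon of the trifluorobenzoyl ring to give a Meisenheimer anion delocalised onto the C4 carbonyl, and loss of fluoride restores aromaticity (addition–elimination SNAr). The closest known reaction type is the base-mediated cyclisation of 1-(2-fluoroaryl)-1,3-diketones to chromones and flavones, the oxygen counterpart of the quinolone closure of 2-fluorobenzoyl enamines. The pyranone closes in a six-membered, formally 6-endo-trig mode at C8a (an intramolecular oxa-Michael addition to the aryl ketone followed by elimination), forming O1–C8a, and no stereocentre is created. O- over C-arylation is enforced by ring size, since the enolate carbon could only close a four-membered ring, and the choice of fluoride needs no control because the two ortho fluorides are equivalent by symmetry and the para fluoride is out of reach. The two fluorides meta to the attacked carbon add inductive activation, and the weak base should spare the prenyl groups, the MOM acetal and the allyl ether.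

Step 9
Reactants: 17 2-[4-(allyloxy)phenyl]-5,7-difluoro-3-(methoxymethoxy)-6,8-bis(3-methylbut-2-en-1-yl)-4H-chromen-4-one
Product: 19 5,7-bis(allyloxy)-2-[4-(allyloxy)phenyl]-3-(methoxymethoxy)-6,8-bis(3-methylbut-2-en-1-yl)-4H-chromen-4-one, via 7-allyloxy-5-fluoro monoether 18 (not isolated)
Conditions: NaH (6 equiv), allyl alcohol (excess), THF/DMSO, 0 → 65 °C
Reagents that add atoms: allyl alcohol, C=CCO
Why: Twofold intermolecular SNAr, in which C7–F is para and C5–F ortho to the C4 carbonyl, each new allyloxy group is meta to the fluoride that remains and so barely deactivates it, and the excess allyl alcohol keeps the medium too weakly basic to move the prenyl double bonds.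

Step 10
Reactants: 19 5,7-bis(allyloxy)-2-[4-(allyloxy)phenyl]-3-(methoxymethoxy)-6,8-bis(3-methylbut-2-en-1-yl)-4H-chromen-4-one
Product: 20 5,7-bis(allyloxy)-2-[4-(allyloxy)phenyl]-3-hydroxy-6,8-bis(3-methylbut-2-en-1-yl)-4H-chromen-4-one
Conditions: conc. aq. HCl (cat.), MeOH/THF, 40 °C
Reagents that add atoms: none
Why: Acid-catalysed transacetalisation removes the MOM group from the enolic 3-oxygen under mild conditions, and because O5 and O7 are still allylated no free phenol sits next to a prenyl group, which rules out acid-induced chroman formation.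

Step 11
Reactants: 20 5,7-bis(allyloxy)-2-[4-(allyloxy)phenyl]-3-hydroxy-6,8-bis(3-methylbut-2-en-1-yl)-4H-chromen-4-one
Product: 21 6,8-diprenylkaempferol
Conditions: Pd(PPh3)4 (cat.), morpholine, degassed THF, rt
Reagents that add atoms: none
Why: Pd(0)-catalysed deallylation (Tsuji–Trost allyl transfer to morpholine) cleaves the three aryl allyl ethers under neutral conditions that do not touch the unactivated prenyl alkenes or the free phenols.

**Compound list**

1 | 1,3,5-trifluorobenzene | Fc1cc(F)cc(F)c1 | starting material
2 | prenyl bromide (1-bromo-3-methylbut-2-ene) | CC(C)=CCBr | starting material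
3 | (2,4,6-trifluorophenyl)lithium | [Li]c1c(F)cc(F)cc1F | intermediate
4 | 1,3,5-trifluoro-2-(3-methylbut-2-en-1-yl)benzene | CC(C)=CCc1c(F)cc(F)cc1F | intermediate
5 | [2,4,6-trifluoro-3-(3-methylbut-2-en-1-yl)phenyl]lithium | [Li]c1c(F)cc(F)c(CC=C(C)C)c1F | intermediate
6 | 1,3,5-trifluoro-2,4-bis(3-methylbut-2-en-1-yl)benzene | CC(C)=CCc1c(F)cc(F)c(CC=C(C)C)c1F | intermediate
7 | methyl glycolate | COC(=O)CO | starting material
8 | methyl 2-(methoxymethoxy)acetate | COCOCC(=O)OC | intermediate
9 | N-methoxy-2-(methoxymethoxy)-N-methylacetamide | COCOCC(=O)N(C)OC | intermediate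
10 | [2,4,6-trifluoro-3,5-bis(3-methylbut-2-en-1-yl)phenyl]lithium | [Li]c1c(F)c(CC=C(C)C)c(F)c(CC=C(C)C)c1F | intermediate
11 | 2-(methoxymethoxy)-1-[2,4,6-trifluoro-3,5-bis(3-methylbut-2-en-1-yl)phenyl]ethan-1-one | COCOCC(=O)c1c(F)c(CC=C(C)C)c(F)c(CC=C(C)C)c1F | intermediate
12 | 4-(allyloxy)benzoic acid | C=CCOc1ccc(C(=O)O)cc1 | starting material
13 | 4-(allyloxy)benzoyl chloride | C=CCOc1ccc(C(Cl)=O)cc1 | intermediate
14 | lithium (Z)-enolate of ketone 11 | COCO/C=C(\O[Li])c1c(F)c(CC=C(C)C)c(F)c(CC=C(C)C)c1F | intermediate
15 | 1-[4-(allyloxy)phenyl]-2-(methoxymethoxy)-3-[2,4,6-trifluoro-3,5-bis(3-methylbut-2-en-1-yl)phenyl]propane-1,3-dione, chelated enol | COCO/C(C(=O)c1c(F)c(CC=C(C)C)c(F)c(CC=C(C)C)c1F)=C(/O)c1ccc(OCC=C)cc1 | intermediate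
16 | potassium enolate of diketone 15 | COCO/C(C(=O)c1c(F)c(CC=C(C)C)c(F)c(CC=C(C)C)c1F)=C(/[O-])c1ccc(OCC=C)cc1.[K+] | intermediate
17 | 2-[4-(allyloxy)phenyl]-5,7-difluoro-3-(methoxymethoxy)-6,8-bis(3-methylbut-2-en-1-yl)-4H-chromen-4-one | C=CCOc1ccc(-c2oc3c(CC=C(C)C)c(F)c(CC=C(C)C)c(F)c3c(=O)c2OCOC)cc1 | intermediate
18 | 7-(allyloxy)-2-[4-(allyloxy)phenyl]-5-fluoro-3-(methoxymethoxy)-6,8-bis(3-methylbut-2-en-1-yl)-4H-chromen-4-one | C=CCOc1ccc(-c2oc3c(CC=C(C)C)c(OCC=C)c(CC=C(C)C)c(F)c3c(=O)c2OCOC)cc1 | intermediate
19 | 5,7-bis(allyloxy)-2-[4-(allyloxy)phenyl]-3-(methoxymethoxy)-6,8-bis(3-methylbut-2-en-1-yl)-4H-chromen-4-one | C=CCOc1ccc(-c2oc3c(CC=C(C)C)c(OCC=C)c(CC=C(C)C)c(OCC=C)c3c(=O)c2OCOC)cc1 | intermediate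
20 | 5,7-bis(allyloxy)-2-[4-(allyloxy)phenyl]-3-hydroxy-6,8-bis(3-methylbut-2-en-1-yl)-4H-chromen-4-one | C=CCOc1ccc(-c2oc3c(CC=C(C)C)c(OCC=C)c(CC=C(C)C)c(OCC=C)c3c(=O)c2O)cc1 | intermediate
21 | 6,8-diprenylkaempferol (no stereocentre) | CC(C)=CCc1c(O)c(CC=C(C)C)c2oc(-c3ccc(O)cc3)c(O)c(=O)c2c1O | target

**Step count**

Total steps: 11. Longest linear sequence: 8 steps (steps 1, 2, 5, 7, 8, 9, 10, 11, from 1,3,5-trifluorobenzene).

**Steps most likely to fail**

1. Step 9. The second fluoride exchange may stall, because the site is flanked by prenyl groups and the first allyloxy group weakens the acceptor strength of the C4 carbonyl. Forcing with hot alkoxide may then shift the prenyl double bonds into conjugation or open the pyranone. The fallback sets out from 17 and exchanges only the more reactive fluoride with one equivalent of sodium allyloxide at 0 °C to rt, so that monoether 18 is isolated. The remaining C5 fluoride is then displaced at rt by the sodium alkoxide of 2-(methylsulfonyl)ethanol (NaH, DMF), a small hydroxide surrogate. This should give the 5-[2-(methylsulfonyl)ethoxy] ether F1, which loses methyl vinyl sulfone by E1cB elimination in the same flask to give the 5-hydroxy flavone F2. O-Allylation of the chelated phenol (allyl bromide, Cs2CO3, DMF, 50 °C) brings the material back to the route at 19.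

2. Step 7. The enolate may be acylated on oxygen (enol ester) or twice instead of once on carbon, and the diketonate may close prematurely on warming. The fallback sets out from 11: the lithium enolate 14 is added to 4-(allyloxy)benzaldehyde at −78 °C in an aldol reaction, which should give the β-hydroxy ketone F3 as a diastereomer mixture. Dess–Martin oxidation (NaHCO3, CH2Cl2) of the secondary alcohol then returns to the route at 15.

3. Step 8. The delocalised diketonate is a weak nucleophile, so ring closure may be slow enough for retro-Claisen cleavage by carbonate or adventitious hydroxide, or intermolecular fluoride displacement, to compete. The fallback sets out from 15 and masks the enol as the trimethylsilyl enol ether F4 (TMSCl, Et3N, CH2Cl2). A catalytic amount of anhydrous fluoride (TBAT or CsF, MeCN, rt to 50 °C) then frees the enolate oxygen without Brønsted base or water; the fluoride expelled in the ring closure desilylates the next molecule, and the sequence comes back to the route at 17.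

**Further compounds**

F1 | step 9 | 7-(allyloxy)-2-[4-(allyloxy)phenyl]-3-(methoxymethoxy)-5-[2-(methylsulfonyl)ethoxy]-6,8-bis(3-methylbut-2-en-1-yl)-4H-chromen-4-one | C=CCOc1ccc(-c2oc3c(CC=C(C)C)c(OCC=C)c(CC=C(C)C)c(OCCS(C)(=O)=O)c3c(=O)c2OCOC)cc1
F2 | step 9 | 7-(allyloxy)-2-[4-(allyloxy)phenyl]-5-hydroxy-3-(methoxymethoxy)-6,8-bis(3-methylbut-2-en-1-yl)-4H-chromen-4-one | C=CCOc1ccc(-c2oc3c(CC=C(C)C)c(OCC=C)c(CC=C(C)C)c(O)c3c(=O)c2OCOC)cc1
F3 | step 7 | 3-[4-(allyloxy)phenyl]-3-hydroxy-2-(methoxymethoxy)-1-[2,4,6-trifluoro-3,5-bis(3-methylbut-2-en-1-yl)phenyl]propan-1-one (racemic syn/anti mixture) | COCOC(C(O)c1ccc(OCC=C)cc1)C(=O)c1c(F)c(CC=C(C)C)c(F)c(CC=C(C)C)c1F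
F4 | step 8 | trimethylsilyl enol ether of diketone 15 | COCO/C(C(=O)c1c(F)c(CC=C(C)C)c(F)c(CC=C(C)C)c1F)=C(/O[Si](C)(C)C)c1ccc(OCC=C)cc1
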